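The route rests on a bond that the target lacks. C5 and C14 stand cis on the tetrahydropyran ring (O, C4, C3, C2, C1, C15), so a temporary C5–C14 bond folds C1–C5 and C14–C18 into a 2-oxabicyclo[2.2.2]octane built from the ten carbons of (R)-carvone. The key step closes this cage in one operation: selenium-induced etherification forms O–C4, sets C4 and leaves a selenide on C5. Its precursor is a cis-carveol derivative with C3–OTBS, a free tertiary C15 hydroxyl and the C4=C5 alkene. Selenoxide elimination and unsymmetrical ozonolysis cut the strap. Suzuki coupling (C12–C13), Nozaki–Hiyama–Kishi ring closure (C7–C8) and CBS reduction finish the macrocycle.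

Key step: step 4

Remark on the chemistry: cembrane numbering is used (C1 = ring CH next to C15Me2, C3 = CHOAc, C4 = O-bearing CMe, C7 = CHOH, C8 = exomethylene carbon). In it the target is 1R,3R,4S,7R,11E. O3 is trans to C5/C14 on the pyran, which corresponds to cis-carveol, so C3 needs no inversion. Hex-4-yn-1-ol, B-bromo-9-BBN and both phosphonium salts are taken as catalogue chemicals.

Step 1
Reactants: 1 (R)-(−)-carvone
Product: 2 (5R)-5-(2-hydroxypropan-2-yl)-2-methylcyclohex-2-en-1-one
Conditions: 50% aq. H2SO4, 0 °C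
Reagents that add atoms: water, O
Why: Acid-catalysed Markovnikov hydration runs through the tertiary C15 cation of the isopropenyl group, while the protonated enone resists attack and the C1 stereocentre is not touched.

Step 2
Reactants: 2 (5R)-5-(2-hydroxypropan-2-yl)-2-methylcyclohex-2-en-1-one
Product: 3 (1R,5R)-5-(2-hydroxypropan-2-yl)-2-methylcyclohex-2-en-1-ol
Conditions: NaBH4, CeCl3·7H2O, MeOH, −20 °C
Reagents that add atoms: none
Why: Luche 1,2-reduction delivers hydride axially to the half-chair enone whose C1 side chain is equatorial, which sets C3 (R) as the pseudo-equatorial alcohol cis to that side chain.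

Step 3
Reactants: 3 (1R,5R)-5-(2-hydroxypropan-2-yl)-2-methylcyclohex-2-en-1-ol
Product: 4 2-[(1R,5R)-5-(tert-butyldimethylsilyloxy)-4-methylcyclohex-3-en-1-yl]propan-2-ol
Conditions: TBSCl, imidazole, DMF, rt
Reagents that add atoms: tert-butyldimethylsilyl chloride, CC(C)(C)[Si](C)(C)Cl
Why: Imidazole-promoted silylation is sterically selective, so the secondary allylic alcohol reacts and the tertiary C15 alcohol stays free.

Step 4
Reactants: 4 2-[(1R,5R)-5-(tert-butyldimethylsilyloxy)-4-methylcyclohex-3-en-1-yl]propan-2-ol; 5 phenylselenenyl chloride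
Product: 7 (1R,4S,6R,7R)-6-(tert-butyldimethylsilyloxy)-1,3,3-trimethyl-7-(phenylselanyl)-2-oxabicyclo[2.2.2]octane, via seleniranium chloride 6 (not isolated)
Conditions: PhSeCl, K2CO3, CH2Cl2, −78 °C to rt
Reagents that add atoms: phenylselenenyl chloride (5), Cl[Se]c1ccccc1
Why: PhSe+ adds reversibly to the C4=C5 alkene; the bulky C3 silyl ether steers it to the opposite face, and only that ion (6) places the C15 hydroxyl for backside attack, so the unproductive ion simply reverts. The tertiary alcohol opens 6 at C4 in an anti, SN2-like manner through a boat cyclohexane, which is a phenylselenoetherification whose closest analogy is the closure of alpha-terpineol-type alcohols to 2-phenylselanyl-1,8-cineoles. The ring closed is the tetrahydropyran O–C15–C1–C2–C3–C4 (6-exo with respect to C4=C5, with C5 outside it), and it forms the third bridge of a 2-oxabicyclo[2.2.2]octane. C4 is set by the tether, since oxygen can reach it only from the face that carries C15 at the carvone-derived centre C1, and C5 is set by the obligatory anti addition, which puts selenium opposite to the new ether bridge. The selectivity needed is attack at C4 rather than 5-exo attack at C5 (6-oxabicyclo[3.2.1]octane); the methyl-bearing tertiary carbon holds most of the positive charge, and a silyl ether is the least electron-withdrawing, non-participating cover for O3. K2CO3 takes up HCl so that neither the allylic silyl ether nor the new di-tertiary ether meets acid.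

Step 5
Reactants: 7 (1R,4S,6R,7R)-6-(tert-butyldimethylsilyloxy)-1,3,3-trimethyl-7-(phenylselanyl)-2-oxabicyclo[2.2.2]octane
Product: 9 (1S,4S,7R)-7-(tert-butyldimethylsilyloxy)-1,3,3-trimethyl-2-oxabicyclo[2.2.2]oct-5-ene, via selenoxide 8 (not isolated)
Conditions: 30% H2O2 (excess), pyridine, CH2Cl2, 0 °C to rt
Reagents that add atoms: none
Why: Oxidation to the selenoxide is followed by spontaneous selenoxide syn-elimination, and because C4 is quaternary the only eclipsed syn hydrogen sits on C14, so only the C5=C14 alkene can form.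

Step 6
Reactants: 9 (1S,4S,7R)-7-(tert-butyldimethylsilyloxy)-1,3,3-trimethyl-2-oxabicyclo[2.2.2]oct-5-ene
Product: 11 methyl (3R,5R,6R)-5-(tert-butyldimethylsilyloxy)-6-formyl-2,2,6-trimethyloxane-3-carboxylate, via methoxy hydroperoxide 10 (not isolated)
Conditions: O3, NaHCO3, CH2Cl2–MeOH 5:1, −78 °C; then Ac2O, Et3N, CH2Cl2, 0 °C to rt
Reagents that add atoms: ozone, [O-][O+]=O; methanol, CO
Why: In this terminus-differentiating ozonolysis the primary ozonide should fragment with the carbonyl oxide on C14, remote from the electron-withdrawing C4–O bond; methanol traps it as 10, and acetylation with base-induced fragmentation turns that end into the methyl ester, while the non-enolisable C5 end stays an aldehyde and C1, C3 and C4 are untouched.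

Step 7
Reactants: 11 methyl (3R,5R,6R)-5-(tert-butyldimethylsilyloxy)-6-formyl-2,2,6-trimethyloxane-3-carboxylate
Product: 12 methyl (3R,5R,6S)-5-(tert-butyldimethylsilyloxy)-6-[2-(1,3-dioxolan-2-yl)ethenyl]-2,2,6-trimethyloxane-3-carboxylate (E/Z mixture)
Conditions: (1,3-dioxolan-2-ylmethyl)PPh3Br, KHMDS (slight deficit), THF, 0 °C to rt
Reagents that add atoms: (1,3-dioxolan-2-ylmethyl)triphenylphosphonium bromide, [Br-].C1COC(O1)C[P+](c1ccccc1)(c1ccccc1)c1ccccc1
Why: Wittig olefination of the non-enolisable aldehyde adds C6 and C7 with C7 already masked as an acetal; the alkene geometry is irrelevant, and the absence of free base protects the C1–H next to the ester.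

Step 8
Reactants: 12 methyl (3R,5R,6S)-5-(tert-butyldimethylsilyloxy)-6-[2-(1,3-dioxolan-2-yl)ethenyl]-2,2,6-trimethyloxane-3-carboxylate
Product: 13 methyl (3R,5R,6S)-5-(tert-butyldimethylsilyloxy)-6-[2-(1,3-dioxolan-2-yl)ethyl]-2,2,6-trimethyloxane-3-carboxylate
Conditions: H2 (1 atm), 5% Pt/C, EtOAc, rt
Reagents that add atoms: none
Why: Heterogeneous catalytic hydrogenation saturates the only C=C bond of the molecule, and platinum rather than palladium limits hydrogenolysis of the allylic C4–O bond.

Step 9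
Reactants: 13 methyl (3R,5R,6S)-5-(tert-butyldimethylsilyloxy)-6-[2-(1,3-dioxolan-2-yl)ethyl]-2,2,6-trimethyloxane-3-carboxylate
Product: 14 (3R,5R,6S)-5-(tert-butyldimethylsilyloxy)-6-[2-(1,3-dioxolan-2-yl)ethyl]-2,2,6-trimethyloxane-3-carbaldehyde
Conditions: DIBAL-H (1.1 equiv), CH2Cl2, −78 °C; Rochelle salt
Reagents that add atoms: none
Why: Partial ester reduction with DIBAL-H stops at the aluminium hemiacetal at low temperature, helped by the crowding around C14, and the acetal and silyl ether are inert.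

Step 10
Reactants: 14 (3R,5R,6S)-5-(tert-butyldimethylsilyloxy)-6-[2-(1,3-dioxolan-2-yl)ethyl]-2,2,6-trimethyloxane-3-carbaldehyde
Product: 15 tert-butyl{[(2S,3R,5S)-2-[2-(1,3-dioxolan-2-yl)ethyl]-5-ethenyl-2,6,6-trimethyloxan-3-yl]oxy}dimethylsilane
Conditions: Ph3PCH3Br, KHMDS, THF, −78 to 0 °C (14 used at once)
Reagents that add atoms: methyltriphenylphosphonium bromide, [Br-].C[P+](c1ccccc1)(c1ccccc1)c1ccccc1
Why: Wittig methylenation adds C13, and the fast addition of the unstabilised ylide at low temperature should outrun enolisation of the hindered C1–H, so the C1 configuration is kept.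

Step 11
Reactants: 15 tert-butyl{[(2S,3R,5S)-2-[2-(1,3-dioxolan-2-yl)ethyl]-5-ethenyl-2,6,6-trimethyloxan-3-yl]oxy}dimethylsilane
Product: 16 (2S,3R,5S)-2-[2-(1,3-dioxolan-2-yl)ethyl]-5-ethenyl-2,6,6-trimethyloxan-3-ol
Conditions: TBAF, THF, rt to 45 °C
Reagents that add atoms: none
Why: Fluoride-induced desilylation frees O3 after the last hydride and ylide steps and before any base-sensitive alkenyl halide is present, and the acetal and vinyl group are inert to it.

Step 12
Reactants: 16 (2S,3R,5S)-2-[2-(1,3-dioxolan-2-yl)ethyl]-5-ethenyl-2,6,6-trimethyloxan-3-ol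
Product: 17 (2S,3R,5S)-2-[2-(1,3-dioxolan-2-yl)ethyl]-5-ethenyl-2,6,6-trimethyloxan-3-yl acetate
Conditions: Ac2O, DMAP (cat.), pyridine, rt
Reagents that add atoms: acetic anhydride, CC(=O)OC(C)=O
Why: DMAP-catalysed acetylation installs the C3 acetate of the target with retention, at a stage where no second hydroxyl competes.

Step 13
Reactants: 18 hex-4-yn-1-ol
Product: 20 (E)-5-iodohex-4-en-1-ol, via alkenylzirconocene 19 (not isolated)
Conditions: Cp2Zr(H)Cl (3 equiv), THF, rt to 40 °C; then I2, 0 °C
Reagents that add atoms: iodine, II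
Why: Syn-hydrozirconation with the Schwartz reagent and iodinolysis with retention fix the E geometry of C11=C12, and excess reagent equilibrates the regioisomers toward zirconium on the less hindered, methyl-bearing C12.

Step 14
Reactants: 20 (E)-5-iodohex-4-en-1-ol
Product: 21 (E)-5-iodohex-4-enal
Conditions: DMP, CH2Cl2, 0 °C to rt
Reagents that add atoms: none
Why: Dess–Martin oxidation takes the primary alcohol (C8) to the aldehyde without touching the alkenyl iodide.

Step 15
Reactants: 21 (E)-5-iodohex-4-enal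
Product: 22 (E)-6-iodohept-5-en-1-yne
Conditions: dimethyl (1-diazo-2-oxopropyl)phosphonate, K2CO3, MeOH, 0 °C to rt
Reagents that add atoms: dimethyl (1-diazo-2-oxopropyl)phosphonate, COP(=O)(OC)C(=[N+]=[N-])C(C)=O
Why: Seyferth–Gilbert homologation in the Ohira–Bestmann variant converts the aldehyde carbon C8 into a terminal alkyne and adds C19 under mild carbonate conditions.

Step 16
Reactants: 22 (E)-6-iodohept-5-en-1-yne
Product: 24 (5E)-2-bromo-6-iodohepta-1,5-diene, via bromoalkenylborane 23 (not isolated)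
Conditions: B-Br-9-BBN, CH2Cl2, 0 °C; then AcOH
Reagents that add atoms: B-bromo-9-borabicyclo[3.3.1]nonane, BrB1C2CCCC1CCC2
Why: Haloboration is specific for terminal alkynes and places bromine on the internal carbon C8, and protonolysis of the C–B bond with acetic acid leaves the 2-bromo-1-alkene.

Step 17
Reactants: 17 (2S,3R,5S)-2-[2-(1,3-dioxolan-2-yl)ethyl]-5-ethenyl-2,6,6-trimethyloxan-3-yl acetate; 24 (5E)-2-bromo-6-iodohepta-1,5-diene
Product: 26 (2S,3R,5R)-5-[(3E)-7-bromo-3-methylocta-3,7-dien-1-yl]-2-[2-(1,3-dioxolan-2-yl)ethyl]-2,6,6-trimethyloxan-3-yl acetate, via B-alkyl borane 25 (not isolated)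
Conditions: 9-BBN-H, THF, rt; then H2O, 24, Pd(dppf)Cl2 (cat.), AsPh3 (cat.), Cs2CO3, DMF, rt
Reagents that add atoms: none
Why: Anti-Markovnikov hydroboration of the only alkene of 17, followed by B-alkyl Suzuki–Miyaura coupling, forms C12–C13 with retention of the E geometry, and palladium inserts into the C–I bond far faster than into the C–Br bond.

Step 18
Reactants: 26 (2S,3R,5R)-5-[(3E)-7-bromo-3-methylocta-3,7-dien-1-yl]-2-[2-(1,3-dioxolan-2-yl)ethyl]-2,6,6-trimethyloxan-3-yl acetate
Product: 27 (2S,3R,5R)-5-[(3E)-7-bromo-3-methylocta-3,7-dien-1-yl]-2,6,6-trimethyl-2-(3-oxopropyl)oxan-3-yl acetate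
Conditions: PPTS (cat.), acetone–H2O, reflux
Reagents that add atoms: water, O
Why: Mild acid-catalysed acetal hydrolysis liberates the C7 aldehyde, which cannot collapse to a six-membered lactol because O3 is already acetylated.

Step 19
Reactants: 27 (2S,3R,5R)-5-[(3E)-7-bromo-3-methylocta-3,7-dien-1-yl]-2,6,6-trimethyl-2-(3-oxopropyl)oxan-3-yl acetate
Product: 28 macrocyclic allylic alcohol (the target skeleton with 1R,3R,4S,11E fixed and C7 as an epimer mixture)
Conditions: CrCl2 (excess), NiCl2 (cat.), DMSO, slow addition to about 2 mM, rt to 50 °C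
Reagents that add atoms: none
Why: In this intramolecular Nozaki–Hiyama–Kishi reaction nickel(0) inserts into the alkenyl C–Br bond, and transmetalation gives an alkenylchromium(III) species that adds only to the aldehyde and tolerates the acetate; this closes the 14-membered ring at C7–C8 and creates the exomethylene carbinol, and the C7 configuration is not relied on here.

Step 20
Reactants: 28 macrocyclic allylic alcohol (C7 epimer mixture)
Product: 29 macrocyclic alpha-methylene ketone (7-oxo analogue of the target, 1R,3R,4S,11E)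
Conditions: DMP, CH2Cl2, 0 °C
Reagents that add atoms: none
Why: Dess–Martin oxidation erases the uncontrolled C7 centre and gives the enone under near-neutral conditions that spare the acetate and both isolated alkenes.

Step 21
Reactants: 29 macrocyclic alpha-methylene ketone
Product: 30 target CNP0202897.1 (1R,3R,4S,7R,11E)
Conditions: (S)-Me-CBS oxazaborolidine, catecholborane, toluene, −78 °C
Reagents that add atoms: none
Why: In the Corey–Bakshi–Shibata reduction the branched alkenyl carbon C8 acts as the large and the C6 methylene chain as the small substituent, so the (S)-oxazaborolidine should deliver hydride to give the 7R alcohol, and catecholborane at low temperature spares the acetate and alkenes.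

Compound list
1 | (R)-(−)-carvone | CC1=CC[C@@H](C(C)=C)CC1=O | starting material
2 | (5R)-5-(2-hydroxypropan-2-yl)-2-methylcyclohex-2-en-1-one | CC1=CC[C@@H](C(C)(C)O)CC1=O | intermediate
3 | (1R,5R)-5-(2-hydroxypropan-2-yl)-2-methylcyclohex-2-en-1-ol | CC1=CC[C@@H](C(C)(C)O)C[C@H]1O | intermediate
4 | 2-[(1R,5R)-5-(tert-butyldimethylsilyloxy)-4-methylcyclohex-3-en-1-yl]propan-2-ol | CC1=CC[C@@H](C(C)(C)O)C[C@H]1O[Si](C)(C)C(C)(C)C | intermediate
5 | phenylselenenyl chloride | Cl[Se]c1ccccc1 | starting material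
6 | seleniranium chloride (Se bridges C4 and C5 on the face opposite to OTBS and C15) | C[C@]12[C@H](O[Si](C)(C)C(C)(C)C)C[C@H](C(C)(C)O)C[C@H]1[Se+]2c1ccccc1.[Cl-] | intermediate
7 | (1R,4S,6R,7R)-6-(tert-butyldimethylsilyloxy)-1,3,3-trimethyl-7-(phenylselanyl)-2-oxabicyclo[2.2.2]octane (OTBS syn, SePh anti to the ether bridge) | C[C@@]12OC(C)(C)[C@@H](C[C@H]1O[Si](C)(C)C(C)(C)C)C[C@H]2[Se]c1ccccc1 | intermediate
8 | selenoxide of 7 | C[C@@]12OC(C)(C)[C@@H](C[C@H]1O[Si](C)(C)C(C)(C)C)C[C@H]2[Se](=O)c1ccccc1 | intermediate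
9 | (1S,4S,7R)-7-(tert-butyldimethylsilyloxy)-1,3,3-trimethyl-2-oxabicyclo[2.2.2]oct-5-ene | C[C@@]12OC(C)(C)[C@@H](C[C@H]1O[Si](C)(C)C(C)(C)C)C=C2 | intermediate
10 | C5 aldehyde with a C14 hydroperoxy(methoxy)methyl group | COC(OO)[C@@H]1C[C@@H](O[Si](C)(C)C(C)(C)C)[C@](C)(C=O)OC1(C)C | intermediate
11 | methyl (3R,5R,6R)-5-(tert-butyldimethylsilyloxy)-6-formyl-2,2,6-trimethyloxane-3-carboxylate | COC(=O)[C@@H]1C[C@@H](O[Si](C)(C)C(C)(C)C)[C@](C)(C=O)OC1(C)C | intermediate
12 | methyl (3R,5R,6S)-5-(tert-butyldimethylsilyloxy)-6-[2-(1,3-dioxolan-2-yl)ethenyl]-2,2,6-trimethyloxane-3-carboxylate (E/Z) | COC(=O)[C@@H]1C[C@@H](O[Si](C)(C)C(C)(C)C)[C@](C)(C=CC2OCCO2)OC1(C)C | intermediate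
13 | methyl (3R,5R,6S)-5-(tert-butyldimethylsilyloxy)-6-[2-(1,3-dioxolan-2-yl)ethyl]-2,2,6-trimethyloxane-3-carboxylate | COC(=O)[C@@H]1C[C@@H](O[Si](C)(C)C(C)(C)C)[C@](C)(CCC2OCCO2)OC1(C)C | intermediate
14 | (3R,5R,6S)-5-(tert-butyldimethylsilyloxy)-6-[2-(1,3-dioxolan-2-yl)ethyl]-2,2,6-trimethyloxane-3-carbaldehyde | O=C[C@@H]1C[C@@H](O[Si](C)(C)C(C)(C)C)[C@](C)(CCC2OCCO2)OC1(C)C | intermediate
15 | tert-butyl{[(2S,3R,5S)-2-[2-(1,3-dioxolan-2-yl)ethyl]-5-ethenyl-2,6,6-trimethyloxan-3-yl]oxy}dimethylsilane | C=C[C@@H]1C[C@@H](O[Si](C)(C)C(C)(C)C)[C@](C)(CCC2OCCO2)OC1(C)C | intermediate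
16 | (2S,3R,5S)-2-[2-(1,3-dioxolan-2-yl)ethyl]-5-ethenyl-2,6,6-trimethyloxan-3-ol | C=C[C@@H]1C[C@@H](O)[C@](C)(CCC2OCCO2)OC1(C)C | intermediate
17 | (2S,3R,5S)-2-[2-(1,3-dioxolan-2-yl)ethyl]-5-ethenyl-2,6,6-trimethyloxan-3-yl acetate | C=C[C@@H]1C[C@@H](OC(C)=O)[C@](C)(CCC2OCCO2)OC1(C)C | intermediate
18 | hex-4-yn-1-ol | CC#CCCCO | starting material
19 | (E)-alkenylzirconocene chloride, O-zirconated | C/C([Zr](Cl)(C1C=CC=C1)C1C=CC=C1)=C\CCCO[Zr](Cl)(C1C=CC=C1)C1C=CC=C1 | intermediate
20 | (E)-5-iodohex-4-en-1-ol | C/C(I)=C\CCCO | intermediate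
21 | (E)-5-iodohex-4-enal | C/C(I)=C\CCC=O | intermediate
22 | (E)-6-iodohept-5-en-1-yne | C/C(I)=C\CCC#C | intermediate
23 | (1Z,5E)-(2-bromo-6-iodohepta-1,5-dienyl)-9-BBN | C/C(I)=C\CC/C(Br)=C/B1C2CCCC1CCC2 | intermediate
24 | (5E)-2-bromo-6-iodohepta-1,5-diene | C/C(I)=C\CCC(Br)=C | intermediate
25 | B-alkyl-9-BBN from 17 (boron on C13) | B1(CC[C@@H]2C[C@@H](OC(C)=O)[C@](C)(CCC3OCCO3)OC2(C)C)C2CCCC1CCC2 | intermediate
26 | (2S,3R,5R)-5-[(3E)-7-bromo-3-methylocta-3,7-dien-1-yl]-2-[2-(1,3-dioxolan-2-yl)ethyl]-2,6,6-trimethyloxan-3-yl acetate | C=C(Br)CC/C=C(\C)CC[C@@H]1C[C@@H](OC(C)=O)[C@](C)(CCC2OCCO2)OC1(C)C | intermediate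
27 | (2S,3R,5R)-5-[(3E)-7-bromo-3-methylocta-3,7-dien-1-yl]-2,6,6-trimethyl-2-(3-oxopropyl)oxan-3-yl acetate | C=C(Br)CC/C=C(\C)CC[C@@H]1C[C@@H](OC(C)=O)[C@](C)(CCC=O)OC1(C)C | intermediate
28 | macrocyclic allylic alcohol, C7 epimer mixture | C=C1CC/C=C(\C)CC[C@@H]2C[C@@H](OC(C)=O)[C@](C)(CCC1O)OC2(C)C | intermediate
29 | macrocyclic alpha-methylene ketone (7-oxo) | C=C1CC/C=C(\C)CC[C@@H]2C[C@@H](OC(C)=O)[C@](C)(CCC1=O)OC2(C)C | intermediate
30 | CNP0202897.1 (1R,3R,4S,7R,11E) | C=C1CC/C=C(\C)CC[C@@H]2C[C@@H](OC(C)=O)[C@](C)(CC[C@H]1O)OC2(C)C | target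

Total step count: 21. Longest linear sequence: 17 (steps 1–12 and 17–21). Steps 13–16 build the side-chain unit in parallel.

Steps most likely to fail

1. Step 4. If the C3–O dipole drains too much charge from C4, the hydroxyl could attack C5 instead of C4, or chloride could intercept the seleniranium ion. The fallback sets out from 4, returns at 9, and uses oxygen instead of selenium as the electrophile.
   - mCPBA (NaHCO3, CH2Cl2, 0 °C) should epoxidise C4=C5 mainly on the face away from the silyl ether to give the epoxy alcohol F1.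
   - Catalytic CSA then lets the C15 hydroxyl open the oxirane at tertiary C4 with inversion, the known way from alpha-terpineol oxide to 2-hydroxy-1,8-cineole, to give the C5 alcohol F2.
   - NaH, CS2 and MeI give the xanthate F3. Its Chugaev pyrolysis is a syn-elimination for which only C14 offers a hydrogen, and it returns alkene 9.

2. Step 6. Regiocontrol in the cycloreversion of the primary ozonide may be lost, which would scramble the ester and aldehyde ends between C5 and C14. The fallback sets out from 9, returns at 14, relies on steric instead of electronic differentiation, and costs three extra steps.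
   - Ozonolysis with NaBH4 work-up gives the C5,C14-diol F4 whatever the ozonide does.
   - PivCl (1 equiv, pyridine, −20 °C) should acylate the C14 hydroxyl, because the C5 hydroxyl is neopentyl and shielded by the silyl ether. This gives the mono-pivalate F5.
   - Dess–Martin oxidation gives the C5 aldehyde F6.
   - The Wittig reaction of step 7 gives the vinyl dioxolane F7, and hydrogenation as in step 8 gives the saturated acetal F8.
   - DIBAL-H (2.2 equiv) removes the pivalate to give the C14 alcohol F9, and Dess–Martin oxidation leads to 14.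

3. Step 19. Activation of the C–Br bond may be sluggish, so that oligomerisation or simple reduction of the halide overtakes ring closure. The fallback sets out from borane 25 and alkyne 22, returns at 28, and closes the ring with an alkyne instead of a halide.
   - 25 is coupled under the conditions of step 17 with 22 in place of 24 to give the enyne acetal F10.
   - PPTS hydrolysis gives the ynal F11.
   - Nickel-catalysed reductive aldehyde–alkyne macrocyclisation (Ni(cod)2, a very bulky N-heterocyclic carbene, Et3SiH, THF, high dilution) joins the aldehyde carbon to the internal alkyne carbon when the ligand is large. It gives the macrocyclic exomethylene triethylsilyl ether F12.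
   - HF·pyridine frees alcohol 28.

Further compounds
F1 | step 4 | epoxy alcohol (oxirane on C4–C5, anti to OTBS and C15) | C[C@]12[C@H](O[Si](C)(C)C(C)(C)C)C[C@H](C(C)(C)O)C[C@H]1O2
F2 | step 4 | C5-hydroxy silyloxy cineole (OH anti to the ether bridge) | C[C@@]12OC(C)(C)[C@@H](C[C@H]1O[Si](C)(C)C(C)(C)C)C[C@H]2O
F3 | step 4 | S-methyl xanthate of F2 | C[C@@]12OC(C)(C)[C@@H](C[C@H]1O[Si](C)(C)C(C)(C)C)C[C@H]2OC(=S)SC
F4 | step 6 | C5,C14-diol | OC[C@@H]1C[C@@H](O[Si](C)(C)C(C)(C)C)[C@](C)(CO)OC1(C)C
F5 | step 6 | C14 mono-pivalate | CC(C)(C)C(=O)OC[C@@H]1C[C@@H](O[Si](C)(C)C(C)(C)C)[C@](C)(CO)OC1(C)C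
F6 | step 6 | C5 aldehyde, C14 pivalate | CC(C)(C)C(=O)OC[C@@H]1C[C@@H](O[Si](C)(C)C(C)(C)C)[C@](C)(C=O)OC1(C)C
F7 | step 6 | vinyl dioxolane, C14 pivalate (E/Z) | CC(C)(C)C(=O)OC[C@@H]1C[C@@H](O[Si](C)(C)C(C)(C)C)[C@](C)(C=CC2OCCO2)OC1(C)C
F8 | step 6 | saturated acetal, C14 pivalate | CC(C)(C)C(=O)OC[C@@H]1C[C@@H](O[Si](C)(C)C(C)(C)C)[C@](C)(CCC2OCCO2)OC1(C)C
F9 | step 6 | C14 alcohol | OC[C@@H]1C[C@@H](O[Si](C)(C)C(C)(C)C)[C@](C)(CCC2OCCO2)OC1(C)C
F10 | step 19 | enyne acetal | C#CCC/C=C(\C)CC[C@@H]1C[C@@H](OC(C)=O)[C@](C)(CCC2OCCO2)OC1(C)C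
F11 | step 19 | ynal | C#CCC/C=C(\C)CC[C@@H]1C[C@@H](OC(C)=O)[C@](C)(CCC=O)OC1(C)C
F12 | step 19 | macrocyclic exomethylene triethylsilyl ether (C7 epimers) | C=C1CC/C=C(\C)CC[C@@H]2C[C@@H](OC(C)=O)[C@](C)(CCC1O[Si](CC)(CC)CC)OC2(C)C
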